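**Assumptions (one line):** ring numbered as cyclooctane-1,3-dione (C1/C3 ketones, C2 carbinol, C4/C6 prenyl CH, C7 quaternary, C8 acyl CH), target = (2R,4S,6S,7R,8R); 5-methylhex-4-enal is bought (otherwise one Claisen step from 2-methylbut-3-en-2-ol and ethyl vinyl ether); the natural C8 epimer is taken to be the thermodynamic one.

## Retrosynthetic overview

1. 18 ⇐ 17: the C8–acyl bond comes from an anionic O→C shift of an isobutyrate parked on the C2 oxygen; C2 (OH, prenyl) comes from prenylation then hydroxylation of a cyclooctane-1,3-dione.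
2. Key step, 13 ⇐ 12 ⇐ 10: the eight-membered 1,3-dione is made by two-carbon ring expansion of a cyclohexanone silyl enol ether (dichloroketene [2+2], then dechlorination and retro-aldol), not by an 8-ring closure or by degrading a bicyclo[3.3.1] PPAP.
3. 10 ⇐ 8 ⇐ 6: C7 is set by trans-selective homoprenyl cuprate addition and C4 by trans α′-prenylation of (R)-3-methyl-4-prenylcyclohexenone.
4. 6 ⇐ 4 ⇐ 1 + 2: C6 is the only catalyst-set centre (organocatalytic Michael, then aldol condensation).
5. Ring order: the six-membered ring is formed first (step 2) and expanded to the eight-membered ring (steps 7–8); no other ring is made.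

## Route

**Step 1**
Reactants: 1 5-methylhex-4-enal; 2 but-3-en-2-one (MVK)
Product: 3 (R)-5-methyl-2-(3-oxobutyl)hex-4-enal
Conditions: (R)-diphenylprolinol TMS ether (10 mol%), ethyl 3,4-dihydroxybenzoate (20 mol%), neat, 4 °C
Reagents that add atoms: none (both reactants incorporated)
Why: Enamine-catalysed Michael addition of an aldehyde to MVK; the (R)-catalyst shields one enamine face so MVK adds to give the (R)-aldehyde, which becomes C6 of the target.

**Step 2**
Reactants: 3
Product: 4 (R)-4-(3-methylbut-2-en-1-yl)cyclohex-2-en-1-one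
Conditions: LiOH, i-PrOH, rt
Reagents that add atoms: none
Why: Intramolecular aldol condensation of the methyl ketone onto the aldehyde; the stereocentre becomes the γ-carbon of the enone and is not enolised under these mild conditions.

**Step 3**
Reactants: 4
Product: 5 trimethyl{[(3R,4R)-3-methyl-4-(3-methylbut-2-en-1-yl)cyclohex-1-en-1-yl]oxy}silane
Conditions: Me2CuLi, TMSCl, THF, −78 °C
Reagents that add atoms: lithium dimethylcuprate, [Li+].C[Cu-]C; chlorotrimethylsilane, C[Si](C)(C)Cl
Why: TMSCl-accelerated Gilman conjugate addition gives the regiodefined enol ether; the C3 configuration (trans) is irrelevant because it is erased in step 4.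

**Step 4**
Reactants: 5
Product: 6 (R)-3-methyl-4-(3-methylbut-2-en-1-yl)cyclohex-2-en-1-one
Conditions: Pd(OAc)2, MeCN, rt
Reagents that add atoms: none
Why: Saegusa–Ito oxidation of the regiodefined enol ether gives only the β-methyl enone; C4 is untouched.

**Step 5**
Reactants: 6; 7 prenyl bromide
Product: 8 (4S,6S)-3-methyl-4,6-bis(3-methylbut-2-en-1-yl)cyclohex-2-en-1-one (4,6-trans)
Conditions: LDA, THF, −78 °C; then 7, HMPA, −78 → −30 °C
Reagents that add atoms: prenyl bromide, CC(C)=CCBr
Why: Kinetic α′-enolate alkylation; the bromide enters anti to the pseudoaxial C4 prenyl group (A1,2 strain with the 3-methyl), giving the trans isomer, which is also the more stable one, and this sets target C4 (the 4R→4S change is a CIP priority switch only).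

**Step 6**
Reactants: 8; 9 5-bromo-2-methylpent-2-ene (as its Grignard reagent)
Product: 10 trimethyl{[(3R,4S,6S)-3-methyl-4,6-bis(3-methylbut-2-en-1-yl)-3-(4-methylpent-3-en-1-yl)cyclohex-1-en-1-yl]oxy}silane
Conditions: 9, Mg, THF; then CuBr·SMe2 (20 mol%), TMSCl, HMPA, THF, −78 °C; Et3N work-up
Reagents that add atoms: (4-methylpent-3-enyl)magnesium bromide, CC(C)=CCC[Mg]Br; chlorotrimethylsilane, C[Si](C)(C)Cl
Why: Cu-catalysed, TMSCl-promoted conjugate addition with axial attack anti to the C4 prenyl group; this puts homoprenyl trans and methyl cis to that prenyl (target C7), and the enolate is trapped regiospecifically on the quaternary side.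

**Step 7**
Reactants: 10; 11 dichloroacetyl chloride
Product: 12 (1S,2S,4S,5R,6S)-8,8-dichloro-5-methyl-2,4-bis(3-methylbut-2-en-1-yl)-5-(4-methylpent-3-en-1-yl)-1-(trimethylsilyloxy)bicyclo[4.2.0]octan-7-one (cis-fused; either facial isomer is usable)
Conditions: 11 (slow addition), Et3N, hexanes, 25 °C
Reagents that add atoms: dichloroketene generated in situ, ClC(Cl)=C=O
Why: Ketene–silyl enol ether [2+2] cycloaddition with the ketene carbonyl bonding to the enol β-carbon; Et3N-generated dichloroketene reacts with the enol ether far faster than with the trisubstituted alkenes, and both new ring-fusion centres are destroyed in step 8.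

**Step 8**
Reactants: 12
Product: 13 (4S,6S,7S)-7-methyl-4,6-bis(3-methylbut-2-en-1-yl)-7-(4-methylpent-3-en-1-yl)cyclooctane-1,3-dione
Conditions: Zn dust, AcOH, i-PrOH/H2O, 0 °C → rt
Reagents that add atoms: none
Why: Reductive dechlorination, then desilylation and retro-aldol cleavage of the central cyclobutane bond (de Mayo-type fragmentation, the same reaction type as the known cycloheptane-1,3-dione preparation) inserts two carbons; C4, C6 and C7 are not touched (7S here is the same geometry as 7R in the target).

**Step 9**
Reactants: 13; 7 prenyl bromide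
Product: 14 (4S,6S,7S)-7-methyl-2,4,6-tris(3-methylbut-2-en-1-yl)-7-(4-methylpent-3-en-1-yl)cyclooctane-1,3-dione (C2 epimers/enol)
Conditions: K2CO3, 7 (1.05 equiv), acetone, rt → 40 °C
Reagents that add atoms: prenyl bromide, CC(C)=CCBr
Why: C-alkylation of the β-diketone monoenolate; only C2 is deprotonated, so C4 cannot epimerise.

**Step 10**
Reactants: 14
Product: 15 (2S,4S,6S,7S)-2-hydroxy-7-methyl-2,4,6-tris(3-methylbut-2-en-1-yl)-7-(4-methylpent-3-en-1-yl)cyclooctane-1,3-dione
Conditions: KHMDS, THF, −78 °C; (±)-trans-2-(phenylsulfonyl)-3-phenyloxaziridine, −78 → −20 °C; AcOH quench at −78 °C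
Reagents that add atoms: Davis oxaziridine, O=S(=O)(c1ccccc1)N1OC1c1ccccc1
Why: Davis enolate hydroxylation; the oxidant is expected to approach anti to the C4 prenyl group (and the C7 homoprenyl), giving OH trans to C4-prenyl (2S here is the same geometry as 2R in the target), and the prenyl alkenes are inert to the oxaziridine.

**Step 11**
Reactants: 15; 16 2-methylpropanoyl chloride
Product: 17 (1S,3S,5S,6S)-6-methyl-1,3,5-tris(3-methylbut-2-en-1-yl)-6-(4-methylpent-3-en-1-yl)-2,8-dioxocyclooctyl 2-methylpropanoate
Conditions: 16, pyridine, DMAP (cat.), CH2Cl2, 0 °C → rt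
Reagents that add atoms: 2-methylpropanoyl chloride, CC(C)C(=O)Cl
Why: DMAP-catalysed acylation of the tertiary α-ketol OH; no stereocentre is involved.

**Step 12**
Reactants: 17
Product: 18 hyphenrone F, (2R,4S,6S,7R,8R)-2-hydroxy-7-methyl-2,4,6-tris(3-methylbut-2-en-1-yl)-7-(4-methylpent-3-en-1-yl)-8-(2-methylpropanoyl)cyclooctane-1,3-dione
Conditions: LDA (1.15 equiv), THF, −78 → −30 °C; AcOH quench at −78 °C; neutral work-up
Reagents that add atoms: none
Why: Proposed new method: kinetic deprotonation of the C8 methylene (in preference to the C4 methine) gives the C1 enolate, which attacks the adjacent C2 ester carbonyl through a five-membered cyclic alkoxide (intramolecular Claisen, a 1,4 O→C acyl shift; closest known types are the Baker–Venkataraman rearrangement and the intramolecular Claisen of α-acyloxy carbonyl compounds used for tetronic acids and 3(2H)-furanones); collapse gives the C2 alkoxide and a β-diketone that is deprotonated irreversibly, which drives the reaction to C8 (transfer to C4 would give a non-enolisable, reversible adduct), and C8 is set on protonation and equilibration with the acyl group trans to homoprenyl and cis to C2–OH (8R).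

## Compound list

1 | 5-methylhex-4-enal | CC(C)=CCCC=O | starting material
2 | but-3-en-2-one | CC(=O)C=C | starting material
3 | (R)-5-methyl-2-(3-oxobutyl)hex-4-enal | O=C[C@@H](CC=C(C)C)CCC(C)=O | intermediate
4 | (R)-4-(3-methylbut-2-en-1-yl)cyclohex-2-en-1-one | O=C1C=C[C@@H](CC=C(C)C)CC1 | intermediate
5 | trimethyl{[(3R,4R)-3-methyl-4-prenylcyclohex-1-en-1-yl]oxy}silane | C[Si](C)(C)OC1=C[C@H](C)[C@@H](CC=C(C)C)CC1 | intermediate
6 | (R)-3-methyl-4-(3-methylbut-2-en-1-yl)cyclohex-2-en-1-one | O=C1C=C(C)[C@@H](CC=C(C)C)CC1 | intermediate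
7 | 1-bromo-3-methylbut-2-ene (prenyl bromide) | CC(C)=CCBr | starting material
8 | (4S,6S)-3-methyl-4,6-bis(3-methylbut-2-en-1-yl)cyclohex-2-en-1-one | O=C1C=C(C)[C@@H](CC=C(C)C)C[C@@H]1CC=C(C)C | intermediate
9 | 5-bromo-2-methylpent-2-ene (homoprenyl bromide) | CC(C)=CCCBr | starting material
10 | (3R,4S,6S)-TMS enol ether (see step 6) | C[Si](C)(C)OC1=C[C@](C)(CCC=C(C)C)[C@@H](CC=C(C)C)C[C@@H]1CC=C(C)C | intermediate
11 | dichloroacetyl chloride | O=C(Cl)C(Cl)Cl | starting material
12 | (1S,2S,4S,5R,6S)-8,8-dichloro-1-(trimethylsilyloxy)bicyclo[4.2.0]octan-7-one cycloadduct (see step 7) | C[Si](C)(C)O[C@@]1(C(Cl)(Cl)C2=O)[C@@H](CC=C(C)C)C[C@H](CC=C(C)C)[C@@](C)(CCC=C(C)C)[C@@H]12 | intermediate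
13 | (4S,6S,7S)-7-methyl-4,6-diprenyl-7-homoprenylcyclooctane-1,3-dione | O=C1CC(=O)[C@@H](CC=C(C)C)C[C@H](CC=C(C)C)[C@@](C)(CCC=C(C)C)C1 | intermediate
14 | (4S,6S,7S)-7-methyl-2,4,6-triprenyl-7-homoprenylcyclooctane-1,3-dione | O=C1C(CC=C(C)C)C(=O)[C@@H](CC=C(C)C)C[C@H](CC=C(C)C)[C@@](C)(CCC=C(C)C)C1 | intermediate
15 | (2S,4S,6S,7S)-2-hydroxy-7-methyl-2,4,6-triprenyl-7-homoprenylcyclooctane-1,3-dione | O=C1[C@@](O)(CC=C(C)C)C(=O)[C@@H](CC=C(C)C)C[C@H](CC=C(C)C)[C@@](C)(CCC=C(C)C)C1 | intermediate
16 | 2-methylpropanoyl chloride | CC(C)C(=O)Cl | starting material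
17 | (1S,3S,5S,6S)-6-methyl-1,3,5-triprenyl-6-homoprenyl-2,8-dioxocyclooctyl 2-methylpropanoate | O=C1[C@@](OC(=O)C(C)C)(CC=C(C)C)C(=O)[C@@H](CC=C(C)C)C[C@H](CC=C(C)C)[C@@](C)(CCC=C(C)C)C1 | intermediate
18 | hyphenrone F | CC(C)=CCC[C@]1(C)[C@@H](CC=C(C)C)C[C@H](CC=C(C)C)C(=O)[C@](O)(CC=C(C)C)C(=O)[C@H]1C(=O)C(C)C | target

## Summary

Total steps: 12. Longest linear sequence: 12 (fully linear from 1 + 2). No protecting groups.

Three steps most likely to fail:

1. **Steps 7–8, ring expansion.** The [2+2] must occur at an enol carbon next to the quaternary centre, and the retro-aldol must cleave the central bond. Fallback: expand from the unhindered side instead. Take 6 through cuprate addition to the ketone, form the kinetic enol ether away from the quaternary carbon (LDA/TMSCl), run the same ketene/Zn sequence, and add the C4 prenyl afterwards by γ-alkylation of the 1,3-dione dianion.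

2. **Step 10, facial selectivity at C2.** The anti-to-C4-prenyl model is unproven in this eight-membered ring. Fallback: reverse the order of C2 bond formation. Acyloxylate C2 of 13 first (enolate plus diisobutyryl peroxide), then C-prenylate. The electrophile that enters second takes the same preferred face, so this gives the opposite C2 epimer and leads directly to 17.

3. **Step 12, O→C acyl shift.** Risks are C4 versus C8 enolisation (with loss of C4 integrity), α-ketol or retro-Claisen side reactions of the C2 alkoxide, and closure to a furanone. Fallback: bring the acyl carbon in at the six-membered-ring stage by trapping the step-6 enolate with isobutyraldehyde (aldol), carry it as a TBS ether, ring-expand from the other α-side, and reveal the β-diketone at the end by desilylation and Dess–Martin oxidation.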